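## The problem

CNP0086724.3 is a daucane diester in which a cyclopentane (C1–C5) and a cycloheptene (C1, C5–C10) are cis-fused across the C1–C5 bond; C1 is quaternary and bears the angular methyl group, C4 is a tertiary isopropyl carbinol, C6 carries the 4-hydroxybenzoate, C8=C9 is a trisubstituted alkene with the C8 methyl group, and C10 carries the isovalerate (1R,4S,5S,6R,10S in daucane numbering). Four of the five stereocentres (C10, C1, C5, C6) are contiguous on a mobile seven-membered ring, so they are best set through rigid intermediates. C6 can come from reagent control, C5 from C6 across a cyclohexene, C1 from C5 by an intramolecular bond migration, and C4 and C10 last, from the convex face of the folded cis-bicycle. The quaternary C1, wedged between the ring fusion and the oxygenated C10, is the hardest atom. The two secondary hydroxyls at C6 and C10 must take different acyl groups, so they should be differentiated from the moment they are made. The tertiary alcohol dehydrates under acid, the allylic isovalerate ionises under Lewis acids, and the phenolic ester tolerates neither hydride nor hydroxide, so all three must arrive late. The enabling feature is that C1 is α to the oxygenated C10: read backwards, C1 and C2 are an isopropenyl group on a cyclohexanol carbon (C10), and C3 is an acetal carbon ending a two-carbon chain on the neighbouring ring carbon C5. One cation–olefin closure (C2–C3) followed by a 1,2-shift of C5 from C10 to C1 then builds both rings, the quaternary centre and the C10 carbonyl.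

## Retrosynthesis

**Ester C–O bonds.** Target 38 is opened at the phenol to acetate 37, and 37 at the C6 ester to alcohol 35 and acid chloride 36. Alcohol 35 goes back through silyl ether 34 to allylic alcohol 32 and anhydride 33. Acylating at a stage where the C6 and C10 hydroxyls are both free is rejected, because both are hindered secondary alcohols with no reliable bias. In 32 the C6 oxygen is still silylated, so the order of acylation is fixed. The forward steps only require that the tertiary C4 hydroxyl stays inert and that the phenol is masked.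

**C10–H, C8–CH3 and C8=C9.** Alcohol 32 comes from β-methyl enone 31 by 1,2-reduction from the convex face. Enone 31 is traced through methyl ketone 30 and enone 29 to ketone 28 (dehydrogenation, conjugate methylation, dehydrogenation). Carrying the methyl group through from the six-membered starting ring was rejected: it adds a ring stereocentre that would have to be trans to the C6 oxygen for the key-step conformer, and nothing in the early steps controls it. The quaternary C1 blocks one side of the C10 ketone, so every enolisation is toward C9 and regiochemistry is not an issue.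

**C4–O bond.** Carbinol 28 comes from alkene 26 by Markovnikov hydration, 26 from alcohol 24 by syn-elimination, and 24 from benzyl ether 23. Adding an isopropyl nucleophile to a C4 ketone was rejected: it would enter from the convex face and leave the hydroxyl on the concave face, the wrong epimer. Oxygen has to be delivered from the convex face to an sp2 C4. This sequence also moves the oxygen that the key step leaves on C3 over to C4.

**C2–C3 and C1–C5 (key step).** Hydroazulenone 23 is taken back to silyl ether 20, a monocyclic cyclohexane whose only permanent stereocentres are C5 and C6. No other cut forms the quaternary centre, both rings and the C10 carbonyl at once. The forward reaction must ionise the acetal selectively, close the six-membered ring through the alkene, and shift C5 before the cation is lost otherwise.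

**C10–C1 bond and the ring stereocentres.** Silyl ether 20 comes from carbinol 19, and 19 from ketone 17 and Grignard reagent 18. Ketone 17 comes from alcohol 16, which is the hydroboration product of cyclohexenyl silyl ether 14. Ether 14 comes from allylic alcohol 13 and enone 12. Hydroboration is preferred over aldol or epoxide-opening routes because hydrogen is delivered to C5 anti to the C6 silyloxy group, which gives the required cis relation of side chain and oxygen by construction. C6 itself comes from a catalyst-controlled enone reduction.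

**C4–C5 bond and C3.** Enone 12 is traced through enone 11, acetal 9 and vinylogous ester 7 to Michael adduct 6, which is made from cyclohexane-1,3-dione 5 and nitroalkene 4. Nitroalkene 4 comes from 2-methylpropanal 1 and nitromethane 2. The dione supplies both oxygens that flank C5, and the nitroalkene supplies C4 with its isopropyl group and C3 at the aldehyde oxidation level. Two traps are avoided. A 2-substituted 1,3-dione is an enol that cannot be reduced cleanly and would close onto a C3 aldehyde to give a furan, so the enol is capped as vinylogous ester 7 before the Nef reaction. One carbonyl is then removed by reduction–hydrolysis rather than by direct ketone reduction. The side-chain centre (future C4) is erased later but must be defined, because it decides whether the isopropyl group is equatorial in the key step and whether H4 ends up syn to the C3 oxygen.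

## Roads not taken

**Alternative 1:** The cut is at C9–C10 and C6–C7. Indium metal converts 3-chloro-2-(chloromethyl)prop-1-ene A2 into a double allyl donor that adds to both formyl groups of cis-dialdehyde A1 and closes the seven-membered ring as methylene diol A3.
- Merits: it is convergent. The seven-membered ring, both carbinol oxygens and the C8 carbon arrive in one step, and no oxidation-state changes are needed at C10.
- Weak points: A1 already contains the quaternary C1 and the cis relation, so the hardest problem is only moved into an enantioselective synthesis of A1. The two new carbinol centres arise from additions to a neopentyl and an α-branched aldehyde without a dependable control element, and one of four diastereomers is needed. The second allylation is a medium-ring closure. The exocyclic alkene must isomerise to C8=C9 and not C7=C8. The two similar secondary hydroxyls of A3 must take different acyl groups. The masked C4 ketone would later take an isopropyl nucleophile from the convex face, giving the wrong C4 epimer.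
- Comparison: Alternative 1 is shorter after ring formation and brings C8 with it, where the chosen plan spends three steps on the methyl group and alkene. Against that, the chosen plan names a control element for every stereocentre and makes the C6 and C10 oxygens in different forms (silyl ether and ketone).

**Alternative 2:** The cut is at C1–C2 and C4–C5. Under TiCl4 the allenylsilane A5 adds to the methyl-bearing carbon of 2,6-dimethylbenzoquinone A4. After a 1,2-silyl shift the enolate closes the cyclopentene to give ene-dione A6.
- Merits: one step from two achiral pieces gives the quaternary C1 with its methyl group, the cis fusion, the isopropyl group on C4, a C3=C4 double bond after protodesilylation, and both C6 and C10 as carbonyls.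
- Weak points: A6 is a hydrindane, so a regioselective one-carbon insertion next to C10 is still needed to reach the seven-membered ring. Attack at the substituted quinone carbon is the sterically disfavoured mode. The annulation has no established enantioselective version, so A6 would be racemic. The two carbonyls of A6 must be told apart and reduced with control.
- Comparison: Alternative 2 reaches the C3=C4 stage in far fewer steps than the chosen plan. The chosen plan offers absolute configuration from two catalytic steps and direct formation of the seven-membered ring in the key step.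

**Alternative 3:** The cut is at C7–C8 and C8–C9. Rh2(OAc)4 turns ethyl diazoacetate A8 into a carbenoid that cyclopropanates the unsubstituted arene bond of indane A7, and electrocyclic opening of the adduct gives cycloheptatriene ester A9.
- Merits: this is the shortest way to the bicyclic skeleton with oxygen on C6 and C10 (as enol ethers), C8 as the ester carbon, and the C4 carbinol already in place on A7.
- Weak points: in A9 the carbons C1 and C5 are sp2. The angular methyl group must still be added to a fully substituted ring-fusion carbon, and C1, C5, C6 and C10 must all be set on a flat triene with only the remote C4 centre to guide them. Cycloheptatrienes equilibrate by hydrogen shifts and by reversible electrocyclic ring closure. The ester must be reduced to a methyl group. The benzylic tertiary silyl ether of A7 ionises easily.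
- Comparison: Alternative 3 is better in step count to the ring system. The chosen plan is longer but creates the quaternary centre and the ring fusion with defined configuration in the step that makes the rings.

Key step: step 13

Remark on the chemistry: the target is taken as drawn (1,5-cis-fused); bicyclic compounds are named in daucane numbering (C1–C5 cyclopentane; C1, C5–C10 cycloheptane; C14 is the methyl on C8 and "14-nor" means it is absent); centres erased later (C10 in 15, 16, 19–22; C3 in 22–25; C8 in 30) are drawn as the epimer the stated model predicts.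

Step 1
Reactants: 1 2-methylpropanal; 2 nitromethane
Product: 4 (E)-3-methyl-1-nitrobut-1-ene, via 3-methyl-1-nitrobutan-2-ol 3 (not isolated)
Conditions: KOt-Bu (5 mol %), THF/t-BuOH, 0 °C; then MsCl, Et3N, CH2Cl2, 0 °C
Reagents that add atoms: none
Why: Henry addition followed by mesylation and E1cB loss of methanesulfonate; the conjugated E-nitroalkene is the thermodynamic product.

Step 2
Reactants: 5 cyclohexane-1,3-dione; 4 (E)-3-methyl-1-nitrobut-1-ene
Product: 6 3-hydroxy-2-[(2S)-3-methyl-1-nitrobutan-2-yl]cyclohex-2-en-1-one
Conditions: cinchona-derived bifunctional squaramide (5 mol %, the quinine- or quinidine-based antipode that gives the S adduct), CH2Cl2, 0 °C to rt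
Reagents that add atoms: none
Why: Organocatalytic Michael addition of a cyclic 1,3-dione to a nitroalkene; the squaramide binds the nitro group while the quinuclidine nitrogen deprotonates the dione, so the enol attacks one alkene face and sets the side-chain centre (future C4) as S.

Step 3
Reactants: 6 3-hydroxy-2-[(2S)-3-methyl-1-nitrobutan-2-yl]cyclohex-2-en-1-one
Product: 7 3-methoxy-2-[(2S)-3-methyl-1-nitrobutan-2-yl]cyclohex-2-en-1-one
Conditions: HC(OMe)3, TsOH (cat.), MeOH, rt
Reagents that add atoms: methanol, CO; trimethyl orthoformate, COC(OC)OC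
Why: Acid-catalysed vinylogous esterification; capping the enol stops retro-Michael loss of the nitroalkene under base and, later, cyclisation of the enol onto the aldehyde carbon to a furan.

Step 4
Reactants: 7 3-methoxy-2-[(2S)-3-methyl-1-nitrobutan-2-yl]cyclohex-2-en-1-one
Product: 9 2-[(2S)-1,1-dimethoxy-3-methylbutan-2-yl]-3-methoxycyclohex-2-en-1-one, via sodium nitronate 8 (not isolated)
Conditions: NaOMe, MeOH, 0 °C; then added to H2SO4/MeOH, −40 °C
Reagents that add atoms: methanol, CO
Why: Nef reaction in its acetal-forming variant: the nitronate is solvolysed in cold methanolic acid directly to the dimethyl acetal, so the free α-branched aldehyde, which could epimerise, never appears.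

Step 5
Reactants: 9 2-[(2S)-1,1-dimethoxy-3-methylbutan-2-yl]-3-methoxycyclohex-2-en-1-one
Product: 11 2-[(2S)-1,1-dimethoxy-3-methylbutan-2-yl]cyclohex-2-en-1-one, via 3-methoxy allylic alcohol 10 (not isolated)
Conditions: i-Bu2AlH, CH2Cl2, −78 °C; then 1 M HCl, THF, 0 °C, short contact
Reagents that add atoms: water, O
Why: Stork–Danheiser-type 1,2-reduction of a vinylogous ester and acid-induced hydrolysis–dehydration of the 3-alkoxy allylic alcohol, which transposes the carbonyl; enol-ether hydrolysis is far faster than hydrolysis of the hindered dimethyl acetal at 0 °C.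

Step 6
Reactants: 11 2-[(2S)-1,1-dimethoxy-3-methylbutan-2-yl]cyclohex-2-en-1-one
Product: 12 2-[(2S)-1,1-bis(benzyloxy)-3-methylbutan-2-yl]cyclohex-2-en-1-one
Conditions: BnOH (3 equiv), CSA (cat.), PhMe, 45 °C, reduced pressure (removal of MeOH)
Reagents that add atoms: benzyl alcohol, OCc1ccccc1
Why: Acid-catalysed transacetalisation driven by removal of methanol; benzyl is chosen because the ether it leaves on C3 after the key step can be cleaved by hydrogenolysis, which a methyl ether cannot.

Step 7
Reactants: 12 2-[(2S)-1,1-bis(benzyloxy)-3-methylbutan-2-yl]cyclohex-2-en-1-one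
Product: 13 (1R)-2-[(2S)-1,1-bis(benzyloxy)-3-methylbutan-2-yl]cyclohex-2-en-1-ol
Conditions: (S)-2-methyl-CBS-oxazaborolidine (15 mol %), BH3·SMe2, THF, −30 °C; MeOH quench
Reagents that add atoms: none
Why: Corey–Bakshi–Shibata reduction of an α-substituted cyclohexenone; the substituted alkenyl arm is the large group, so the (S)-catalyst should give the 1R carbinol (future C6), and the minor antipode of the side-chain centre becomes a separable diastereomer.

Step 8
Reactants: 13 (1R)-2-[(2S)-1,1-bis(benzyloxy)-3-methylbutan-2-yl]cyclohex-2-en-1-ol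
Product: 14 tert-butyl{[(1R)-2-[(2S)-1,1-bis(benzyloxy)-3-methylbutan-2-yl]cyclohex-2-en-1-yl]oxy}diphenylsilane
Conditions: TBDPSCl, imidazole, DMF, rt
Reagents that add atoms: tert-butyl(chloro)diphenylsilane, CC(C)(C)[Si](Cl)(c1ccccc1)c1ccccc1
Why: Silylation with a silyl chloride (silyl triflates are avoided because they ionise acetals); the bulky, weakly basic diphenylsilyl ether oxygen is chosen so that it does not attack the oxocarbenium ion in the key step.

Step 9
Reactants: 14 tert-butyl{[(1R)-2-[(2S)-1,1-bis(benzyloxy)-3-methylbutan-2-yl]cyclohex-2-en-1-yl]oxy}diphenylsilane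
Product: 16 (1R,2S,3R)-2-[(2S)-1,1-bis(benzyloxy)-3-methylbutan-2-yl]-3-[(tert-butyldiphenylsilyl)oxy]cyclohexan-1-ol, via alkylborane 15 (not isolated)
Conditions: BH3·THF, THF, 0 °C to rt; then NaOH, H2O2, 0 °C
Reagents that add atoms: hydrogen peroxide, OO
Why: Hydroboration–oxidation of a trisubstituted cycloalkene: boron goes to the unsubstituted alkene carbon, and boron and hydrogen add syn to the face opposite the pseudoaxial allylic silyloxy group; this sets C5 with the side chain cis to the silyloxy group and the new hydroxyl trans to both.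

Step 10
Reactants: 16 (1R,2S,3R)-2-[(2S)-1,1-bis(benzyloxy)-3-methylbutan-2-yl]-3-[(tert-butyldiphenylsilyl)oxy]cyclohexan-1-ol
Product: 17 (2R,3R)-2-[(2S)-1,1-bis(benzyloxy)-3-methylbutan-2-yl]-3-[(tert-butyldiphenylsilyl)oxy]cyclohexan-1-one
Conditions: Dess–Martin periodinane, NaHCO3, CH2Cl2, 0 °C to rt
Reagents that add atoms: none
Why: Dess–Martin oxidation under buffered, non-basic conditions, so that the α-centre (C5) does not epimerise and the β-silyloxy group is not eliminated.

Step 11
Reactants: 17 (2R,3R)-2-[(2S)-1,1-bis(benzyloxy)-3-methylbutan-2-yl]-3-[(tert-butyldiphenylsilyl)oxy]cyclohexan-1-one; 18 isopropenylmagnesium bromide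
Product: 19 (1S,2R,3R)-2-[(2S)-1,1-bis(benzyloxy)-3-methylbutan-2-yl]-3-[(tert-butyldiphenylsilyl)oxy]-1-(prop-1-en-2-yl)cyclohexan-1-ol
Conditions: CeCl3 (anhydrous), THF, −78 °C
Reagents that add atoms: none
Why: Organocerium addition to an enolisable α-branched ketone (low basicity suppresses enolisation and β-elimination); equatorial attack anti to the axial β-silyloxy group should put the isopropenyl group trans to the side chain, though either carbinol epimer would serve because this carbon becomes the ketone.

Step 12
Reactants: 19 (1S,2R,3R)-2-[(2S)-1,1-bis(benzyloxy)-3-methylbutan-2-yl]-3-[(tert-butyldiphenylsilyl)oxy]-1-(prop-1-en-2-yl)cyclohexan-1-ol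
Product: 20 {[(1S,2R,3R)-2-[(2S)-1,1-bis(benzyloxy)-3-methylbutan-2-yl]-3-[(tert-butyldiphenylsilyl)oxy]-1-(prop-1-en-2-yl)cyclohexyl]oxy}trimethylsilane
Conditions: N-(trimethylsilyl)imidazole, CH2Cl2, rt to 40 °C
Reagents that add atoms: N-(trimethylsilyl)imidazole, C[Si](C)(C)n1ccnc1
Why: Silylation of a hindered tertiary alcohol with a neutral, powerful silyl donor that leaves the acetal untouched; the silyl ether is the pinacol terminator of the next step and prevents closure of the hydroxyl onto the acetal.

Step 13
Reactants: 20 {[(1S,2R,3R)-2-[(2S)-1,1-bis(benzyloxy)-3-methylbutan-2-yl]-3-[(tert-butyldiphenylsilyl)oxy]-1-(prop-1-en-2-yl)cyclohexyl]oxy}trimethylsilane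
Product: 23 (1R,3S,4S,5S,6R)-3-(benzyloxy)-6-[(tert-butyldiphenylsilyl)oxy]-14-nordaucan-10-one, via O-benzyl oxocarbenium ion 21 (not isolated), via bicyclic tertiary carbocation 22 (not isolated)
Conditions: SnCl4 (1.5 equiv), CH2Cl2, −78 to −23 °C; NaHCO3 (aq)
Reagents that add atoms: none
Why: SnCl4 ionises the dibenzyl acetal to the E-oxocarbenium ion 21, whose carbon is attacked by the terminal carbon of the isopropenyl group (C2–C3) in a six-membered closure that is endo with respect to the alkene, through a chair with equatorial isopropyl and benzyloxy groups, giving the trans-fused tertiary cation 22 at C1. The ring bond C10–C5 then shifts to C1 (pinacol step), which contracts the new six-membered ring to the cyclopentane, enlarges the cyclohexane to the cycloheptane and, after loss of the trimethylsilyl group to chloride, leaves the C10 ketone. The closest known reaction type is the Prins cyclisation–pinacol rearrangement of 1-alkenylcycloalkanol silyl ethers bearing an acetal side chain (ring-enlarging cyclopentane annulation); benzyl for methyl on the acetal oxygen is a spectator change, since dibenzyl acetals are standard oxocarbenium precursors in Lewis acid-mediated allylations. C1 is set because C5 migrates suprafacially and with retention to the cation face to which it is tethered, which can only give the 1,5-cis fusion with the methyl group cis to H5; C5 and C6 are carried over unchanged. The transient C3 centre follows from the equatorial benzyloxy group in the chair, so the ether should end up trans to the isopropyl group and cis to H4, as step 15 requires. The step needs ionisation of the acetal rather than of the tertiary allylic silyl ether (the acetal is the more basic site at low temperature), attack by the alkene rather than by the C6 oxygen (secured by the bulky diphenylsilyl ether), and the shift rather than proton loss (secured by the silyloxy lone pair on C10, which makes the shift fast and irreversible).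

Step 14
Reactants: 23 (1R,3S,4S,5S,6R)-3-(benzyloxy)-6-[(tert-butyldiphenylsilyl)oxy]-14-nordaucan-10-one
Product: 24 (1R,3S,4S,5S,6R)-6-[(tert-butyldiphenylsilyl)oxy]-3-hydroxy-14-nordaucan-10-one
Conditions: H2 (1 atm), Pd/C (10 wt % palladium on carbon), EtOAc, rt
Reagents that add atoms: none
Why: Hydrogenolysis of a benzyl ether; ketone, silyl ether and all stereocentres are untouched.

Step 15
Reactants: 24 (1R,3S,4S,5S,6R)-6-[(tert-butyldiphenylsilyl)oxy]-3-hydroxy-14-nordaucan-10-one
Product: 26 (1R,5S,6R)-6-[(tert-butyldiphenylsilyl)oxy]-14-nordauc-3-en-10-one, via triethylammonium sulfamate ester 25 (not isolated)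
Conditions: Burgess reagent (methyl N-(triethylammoniosulfonyl)carbamate), PhMe, rt to 80 °C
Reagents that add atoms: none
Why: Burgess dehydration, a thermal syn-elimination of the sulfamate ester; the C3 oxygen and the tertiary C4 hydrogen are cis on the concave face, and the ion-pair character of the transition state favours the more substituted C3=C4 alkene over the C2=C3 isomer.

Step 16
Reactants: 26 (1R,5S,6R)-6-[(tert-butyldiphenylsilyl)oxy]-14-nordauc-3-en-10-one
Product: 28 (1R,4S,5S,6R)-6-[(tert-butyldiphenylsilyl)oxy]-4-hydroxy-14-nordaucan-10-one, via tertiary hydroperoxide 27 (not isolated)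
Conditions: Mn(dpm)3 (tris(dipivaloylmethanato)manganese, 10 mol %), PhSiH3, O2 (1 atm), i-PrOH/CH2Cl2, 0 °C; then PPh3
Reagents that add atoms: dioxygen, O=O
Why: Mukaiyama hydration: hydrogen-atom transfer from a manganese hydride to C3, capture of the tertiary C4 radical by O2 and reduction of the hydroperoxide; O2 should approach the planar radical from the convex face of the cis-bicycle, anti to C6, placing the hydroxyl cis to H5 and the angular methyl group (4S).

Step 17
Reactants: 28 (1R,4S,5S,6R)-6-[(tert-butyldiphenylsilyl)oxy]-4-hydroxy-14-nordaucan-10-one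
Product: 29 (1R,4S,5S,6R)-6-[(tert-butyldiphenylsilyl)oxy]-4-hydroxy-14-nordauc-8-en-10-one
Conditions: IBX (2-iodoxybenzoic acid), DMSO/PhMe, 70 °C
Reagents that add atoms: none
Why: IBX dehydrogenation of a ketone through its enol; only C9 carries α-hydrogens, so the alkene can form only at C8–C9.

Step 18
Reactants: 29 (1R,4S,5S,6R)-6-[(tert-butyldiphenylsilyl)oxy]-4-hydroxy-14-nordauc-8-en-10-one
Product: 30 (1R,4S,5S,6R,8R)-6-[(tert-butyldiphenylsilyl)oxy]-4-hydroxydaucan-10-one
Conditions: Me2CuLi (from MeLi and CuI, 2.5 equiv), Et2O, −40 to 0 °C; NH4Cl/NH3 (aq)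
Reagents that add atoms: lithium dimethylcuprate, [Li+].C[Cu-]C
Why: Conjugate addition of a Gilman cuprate to a cycloheptenone (one equivalent is consumed by the tertiary hydroxyl); the new C8 centre, methyl expected on the convex face, is erased in the next step.

Step 19
Reactants: 30 (1R,4S,5S,6R,8R)-6-[(tert-butyldiphenylsilyl)oxy]-4-hydroxydaucan-10-one
Product: 31 (1R,4S,5S,6R)-6-[(tert-butyldiphenylsilyl)oxy]-4-hydroxydauc-8-en-10-one
Conditions: IBX, DMSO/PhMe, 75 °C
Reagents that add atoms: none
Why: Second IBX dehydrogenation, again regiodefined by the quaternary C1, now giving the β-methyl enone.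

Step 20
Reactants: 31 (1R,4S,5S,6R)-6-[(tert-butyldiphenylsilyl)oxy]-4-hydroxydauc-8-en-10-one
Product: 32 (1R,4S,5S,6R,10S)-6-[(tert-butyldiphenylsilyl)oxy]dauc-8-ene-4,10-diol
Conditions: NaBH4, CeCl3·7H2O, MeOH, −78 to −40 °C
Reagents that add atoms: none
Why: Luche 1,2-reduction; hydride should come from the convex face because the concave face is covered by the cyclopentane with its isopropyl group and by the C6 silyloxy group, giving the 10S alcohol with the hydroxyl trans to the angular methyl group.

Step 21
Reactants: 32 (1R,4S,5S,6R,10S)-6-[(tert-butyldiphenylsilyl)oxy]dauc-8-ene-4,10-diol; 33 3-methylbutanoic anhydride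
Product: 34 (1R,4S,5S,6R,10S)-6-[(tert-butyldiphenylsilyl)oxy]-4-hydroxydauc-8-en-10-yl 3-methylbutanoate
Conditions: Et3N, DMAP (cat.), CH2Cl2, rt
Reagents that add atoms: none
Why: DMAP-catalysed acylation with an anhydride; the secondary allylic hydroxyl reacts and the hindered tertiary C4 hydroxyl does not.

Step 22
Reactants: 34 (1R,4S,5S,6R,10S)-6-[(tert-butyldiphenylsilyl)oxy]-4-hydroxydauc-8-en-10-yl 3-methylbutanoate
Product: 35 (1R,4S,5S,6R,10S)-4,6-dihydroxydauc-8-en-10-yl 3-methylbutanoate
Conditions: Bu4NF, AcOH, THF, 0 °C to rt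
Reagents that add atoms: none
Why: Fluoride cleavage of the silyl ether, buffered with acetic acid so that the ester neither migrates nor hydrolyses.

Step 23
Reactants: 35 (1R,4S,5S,6R,10S)-4,6-dihydroxydauc-8-en-10-yl 3-methylbutanoate; 36 4-(acetyloxy)benzoyl chloride
Product: 37 (1R,4S,5S,6R,10S)-4-hydroxy-10-[(3-methylbutanoyl)oxy]dauc-8-en-6-yl 4-(acetyloxy)benzoate
Conditions: pyridine, DMAP (cat.), CH2Cl2, 0 °C to rt
Reagents that add atoms: none
Why: Acylation of the secondary C6 alcohol with an acid chloride under nucleophilic catalysis; the phenol is carried as its acetate so that the acid chloride cannot self-condense, and the tertiary hydroxyl stays free.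

Step 24
Reactants: 37 (1R,4S,5S,6R,10S)-4-hydroxy-10-[(3-methylbutanoyl)oxy]dauc-8-en-6-yl 4-(acetyloxy)benzoate
Product: 38 (1R,4S,5S,6R,10S)-4-hydroxy-10-[(3-methylbutanoyl)oxy]dauc-8-en-6-yl 4-hydroxybenzoate
Conditions: pyrrolidine (1.2 equiv), CH2Cl2, 0 °C
Reagents that add atoms: none
Why: Aminolysis of the aryl acetate, which is far more electrophilic (phenoxide leaving group) than the benzoate and the hindered isovalerate, releases the phenol and gives the target.

## Compound list

1 | 2-methylpropanal | CC(C)C=O | starting material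
2 | nitromethane | C[N+](=O)[O-] | starting material
3 | 3-methyl-1-nitrobutan-2-ol (racemic) | CC(C)C(O)C[N+](=O)[O-] | intermediate (not isolated)
4 | (E)-3-methyl-1-nitrobut-1-ene | CC(C)/C=C/[N+](=O)[O-] | intermediate
5 | cyclohexane-1,3-dione | O=C1CCCC(=O)C1 | starting material
6 | 3-hydroxy-2-[(2S)-3-methyl-1-nitrobutan-2-yl]cyclohex-2-en-1-one | O=C1CCCC(O)=C1[C@H](C(C)C)C[N+](=O)[O-] | intermediate
7 | 3-methoxy-2-[(2S)-3-methyl-1-nitrobutan-2-yl]cyclohex-2-en-1-one | O=C1CCCC(OC)=C1[C@H](C(C)C)C[N+](=O)[O-] | intermediate
8 | sodium (2S)-2-(2-methoxy-6-oxocyclohex-1-en-1-yl)-3-methylbutane-1-nitronate | O=C1CCCC(OC)=C1[C@H](C(C)C)C=[N+]([O-])[O-].[Na+] | intermediate (not isolated)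
9 | 2-[(2S)-1,1-dimethoxy-3-methylbutan-2-yl]-3-methoxycyclohex-2-en-1-one | O=C1CCCC(OC)=C1[C@H](C(C)C)C(OC)OC | intermediate
10 | 2-[(2S)-1,1-dimethoxy-3-methylbutan-2-yl]-3-methoxycyclohex-2-en-1-ol (both carbinol epimers) | OC1CCCC(OC)=C1[C@H](C(C)C)C(OC)OC | intermediate (not isolated)
11 | 2-[(2S)-1,1-dimethoxy-3-methylbutan-2-yl]cyclohex-2-en-1-one | O=C1CCCC=C1[C@H](C(C)C)C(OC)OC | intermediate
12 | 2-[(2S)-1,1-bis(benzyloxy)-3-methylbutan-2-yl]cyclohex-2-en-1-one | O=C1CCCC=C1[C@H](C(C)C)C(OCc2ccccc2)OCc2ccccc2 | intermediate
13 | (1R)-2-[(2S)-1,1-bis(benzyloxy)-3-methylbutan-2-yl]cyclohex-2-en-1-ol | C1CC=C([C@H](C(C)C)C(OCc2ccccc2)OCc2ccccc2)[C@H](O)C1 | intermediate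
14 | tert-butyl{[(1R)-2-[(2S)-1,1-bis(benzyloxy)-3-methylbutan-2-yl]cyclohex-2-en-1-yl]oxy}diphenylsilane | C1CC=C([C@H](C(C)C)C(OCc2ccccc2)OCc2ccccc2)[C@H](O[Si](c2ccccc2)(c2ccccc2)C(C)(C)C)C1 | intermediate
15 | {(1R,2R,3R)-2-[(2S)-1,1-bis(benzyloxy)-3-methylbutan-2-yl]-3-[(tert-butyldiphenylsilyl)oxy]cyclohexyl}borane | C1C[C@@H](B)[C@H]([C@H](C(C)C)C(OCc2ccccc2)OCc2ccccc2)[C@H](O[Si](c2ccccc2)(c2ccccc2)C(C)(C)C)C1 | intermediate (not isolated)
16 | (1R,2S,3R)-2-[(2S)-1,1-bis(benzyloxy)-3-methylbutan-2-yl]-3-[(tert-butyldiphenylsilyl)oxy]cyclohexan-1-ol | C1C[C@@H](O)[C@H]([C@H](C(C)C)C(OCc2ccccc2)OCc2ccccc2)[C@H](O[Si](c2ccccc2)(c2ccccc2)C(C)(C)C)C1 | intermediate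
17 | (2R,3R)-2-[(2S)-1,1-bis(benzyloxy)-3-methylbutan-2-yl]-3-[(tert-butyldiphenylsilyl)oxy]cyclohexan-1-one | C1CC(=O)[C@H]([C@H](C(C)C)C(OCc2ccccc2)OCc2ccccc2)[C@H](O[Si](c2ccccc2)(c2ccccc2)C(C)(C)C)C1 | intermediate
18 | isopropenylmagnesium bromide (prop-1-en-2-ylmagnesium bromide) | CC(=C)[Mg]Br | starting material
19 | (1S,2R,3R)-2-[(2S)-1,1-bis(benzyloxy)-3-methylbutan-2-yl]-3-[(tert-butyldiphenylsilyl)oxy]-1-(prop-1-en-2-yl)cyclohexan-1-ol | C1C[C@@](O)(C(C)=C)[C@H]([C@H](C(C)C)C(OCc2ccccc2)OCc2ccccc2)[C@H](O[Si](c2ccccc2)(c2ccccc2)C(C)(C)C)C1 | intermediate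
20 | {[(1S,2R,3R)-2-[(2S)-1,1-bis(benzyloxy)-3-methylbutan-2-yl]-3-[(tert-butyldiphenylsilyl)oxy]-1-(prop-1-en-2-yl)cyclohexyl]oxy}trimethylsilane (key-step precursor) | C1C[C@@](O[Si](C)(C)C)(C(C)=C)[C@H]([C@H](C(C)C)C(OCc2ccccc2)OCc2ccccc2)[C@H](O[Si](c2ccccc2)(c2ccccc2)C(C)(C)C)C1 | intermediate
21 | (E)-O-benzyl oxocarbenium ion formed from 20 by loss of one benzyloxy group | C1C[C@@](O[Si](C)(C)C)(C(C)=C)[C@H]([C@H](C(C)C)/C=[O+]/Cc2ccccc2)[C@H](O[Si](c2ccccc2)(c2ccccc2)C(C)(C)C)C1 | intermediate (not isolated)
22 | trans-fused bicyclic tertiary carbocation (cation at C1; new ring C10–C1–C2–C3–C4–C5 with equatorial benzyloxy and isopropyl groups) | C1C[C@@]2(O[Si](C)(C)C)[C+](C)C[C@H](OCc3ccccc3)[C@@H](C(C)C)[C@@H]2[C@H](O[Si](c3ccccc3)(c3ccccc3)C(C)(C)C)C1 | intermediate (not isolated)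
23 | (1R,3S,4S,5S,6R)-3-(benzyloxy)-6-[(tert-butyldiphenylsilyl)oxy]-14-nordaucan-10-one (key-step product; 1-Me, 5-H and 4-isopropyl on one face, 3-O and 6-O on the other) | C1CC(=O)[C@]2(C)C[C@H](OCc3ccccc3)[C@@H](C(C)C)[C@@H]2[C@H](O[Si](c3ccccc3)(c3ccccc3)C(C)(C)C)C1 | intermediate
24 | (1R,3S,4S,5S,6R)-6-[(tert-butyldiphenylsilyl)oxy]-3-hydroxy-14-nordaucan-10-one | C1CC(=O)[C@]2(C)C[C@H](O)[C@@H](C(C)C)[C@@H]2[C@H](O[Si](c3ccccc3)(c3ccccc3)C(C)(C)C)C1 | intermediate
25 | triethylammonium salt of the 3-O-[N-(methoxycarbonyl)sulfamate] of 24 | C1CC(=O)[C@]2(C)C[C@H](OS(=O)(=O)[N-]C(=O)OC)[C@@H](C(C)C)[C@@H]2[C@H](O[Si](c3ccccc3)(c3ccccc3)C(C)(C)C)C1.CC[NH+](CC)CC | intermediate (not isolated)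
26 | (1R,5S,6R)-6-[(tert-butyldiphenylsilyl)oxy]-14-nordauc-3-en-10-one | C1CC(=O)[C@]2(C)CC=C(C(C)C)[C@@H]2[C@H](O[Si](c3ccccc3)(c3ccccc3)C(C)(C)C)C1 | intermediate
27 | (1R,4S,5S,6R)-6-[(tert-butyldiphenylsilyl)oxy]-4-hydroperoxy-14-nordaucan-10-one | C1CC(=O)[C@]2(C)CC[C@](OO)(C(C)C)[C@@H]2[C@H](O[Si](c3ccccc3)(c3ccccc3)C(C)(C)C)C1 | intermediate (not isolated)
28 | (1R,4S,5S,6R)-6-[(tert-butyldiphenylsilyl)oxy]-4-hydroxy-14-nordaucan-10-one | C1CC(=O)[C@]2(C)CC[C@](O)(C(C)C)[C@@H]2[C@H](O[Si](c3ccccc3)(c3ccccc3)C(C)(C)C)C1 | intermediate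
29 | (1R,4S,5S,6R)-6-[(tert-butyldiphenylsilyl)oxy]-4-hydroxy-14-nordauc-8-en-10-one | C1=CC(=O)[C@]2(C)CC[C@](O)(C(C)C)[C@@H]2[C@H](O[Si](c3ccccc3)(c3ccccc3)C(C)(C)C)C1 | intermediate
30 | (1R,4S,5S,6R,8R)-6-[(tert-butyldiphenylsilyl)oxy]-4-hydroxydaucan-10-one | C[C@H]1CC(=O)[C@]2(C)CC[C@](O)(C(C)C)[C@@H]2[C@H](O[Si](c3ccccc3)(c3ccccc3)C(C)(C)C)C1 | intermediate
31 | (1R,4S,5S,6R)-6-[(tert-butyldiphenylsilyl)oxy]-4-hydroxydauc-8-en-10-one | CC1=CC(=O)[C@]2(C)CC[C@](O)(C(C)C)[C@@H]2[C@H](O[Si](c3ccccc3)(c3ccccc3)C(C)(C)C)C1 | intermediate
32 | (1R,4S,5S,6R,10S)-6-[(tert-butyldiphenylsilyl)oxy]dauc-8-ene-4,10-diol | CC1=C[C@H](O)[C@]2(C)CC[C@](O)(C(C)C)[C@@H]2[C@H](O[Si](c3ccccc3)(c3ccccc3)C(C)(C)C)C1 | intermediate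
33 | 3-methylbutanoic anhydride (isovaleric anhydride) | CC(C)CC(=O)OC(=O)CC(C)C | starting material
34 | (1R,4S,5S,6R,10S)-6-[(tert-butyldiphenylsilyl)oxy]-4-hydroxydauc-8-en-10-yl 3-methylbutanoate | CC1=C[C@H](OC(=O)CC(C)C)[C@]2(C)CC[C@](O)(C(C)C)[C@@H]2[C@H](O[Si](c3ccccc3)(c3ccccc3)C(C)(C)C)C1 | intermediate
35 | (1R,4S,5S,6R,10S)-4,6-dihydroxydauc-8-en-10-yl 3-methylbutanoate | CC1=C[C@H](OC(=O)CC(C)C)[C@]2(C)CC[C@](O)(C(C)C)[C@@H]2[C@H](O)C1 | intermediate
36 | 4-(acetyloxy)benzoyl chloride | CC(=O)Oc1ccc(cc1)C(Cl)=O | starting material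
37 | (1R,4S,5S,6R,10S)-4-hydroxy-10-[(3-methylbutanoyl)oxy]dauc-8-en-6-yl 4-(acetyloxy)benzoate | CC1=C[C@H](OC(=O)CC(C)C)[C@]2(C)CC[C@](O)(C(C)C)[C@@H]2[C@H](OC(=O)c3ccc(OC(C)=O)cc3)C1 | intermediate
38 | (1R,4S,5S,6R,10S)-4-hydroxy-10-[(3-methylbutanoyl)oxy]dauc-8-en-6-yl 4-hydroxybenzoate (CNP0086724.3) | CC1=C[C@H](OC(=O)CC(C)C)[C@]2(C)CC[C@](O)(C(C)C)[C@@H]2[C@H](OC(=O)c2ccc(O)cc2)C1 | target

## Step count and least certain steps

Total step count: 24. Longest linear sequence: 24 steps (steps 1–24, counted from 2-methylpropanal 1 and nitromethane 2 through nitroalkene 4 to target 38). The route is fully linear; cyclohexane-1,3-dione 5, Grignard reagent 18, anhydride 33 and acid chloride 36 enter it as purchased materials.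

**Step 13 (key step).** The cation may be intercepted before the 1,2-shift, by proton loss from C1 or by capture of the oxocarbenium ion by the C6 ether oxygen with loss of its silyl group. The cause is that the alkene must attack through a chair that carries two axial silyloxy groups. The fallback sets out from carbinol 19. A catalytic amount of pyridinium tosylate in warm benzene should expel one benzyl alcohol and close the C10 hydroxyl onto C3, giving the cis-fused cyclic benzyl acetal F1. With SnCl4 this acetal can open at the ring oxygen to the same oxocarbenium ion, now with a tin alkoxide on C10. This is the alkoxide-terminated mode of the Prins–pinacol reaction, and the stronger donor should speed the shift. The route is rejoined at 23.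

**Step 15.** Elimination may go toward C2, because the syn hydrogen on C2 is less hindered than the tertiary hydrogen on C4. The same happens if the key step delivers some of the C3 epimer, which has no syn hydrogen on C4. The fallback sets out from alcohol 24. Iodine, triphenylphosphine and imidazole should give, with inversion, the convex-face 3-iodide F2, in which the C4 hydrogen is anti to the leaving group. DBU in hot toluene then effects an anti E2 elimination with Zaitsev orientation. The route is rejoined at 26.

**Step 16.** Facial selectivity in the oxygen capture may be poor, because the C4 radical is planar and flanked by the isopropyl group. Some reduction of the radical to the alkane is also possible. The fallback sets out from alkene 26. Buffered mCPBA should give the convex-face 3,4-epoxide F3. LiAlH4 in THF opens it at the less substituted C3 and also reduces the C10 ketone, giving 4,10-diol F4. Dess–Martin periodinane then reoxidises only the secondary alcohol. The route is rejoined at 28.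

**Step 2.** Enantioselectivity may be low and the adduct may erode by retro-Michael reaction, because aliphatic nitroalkenes bind hydrogen-bond catalysts less firmly than aryl ones and the dione is a good leaving group. The fallback sets out from 4 and 5 and moves the control to step 7. Triethylamine gives racemic material, that is 6 together with its (R)-nitro dione F5. Steps 3–6 then carry along the (R)-vinylogous ester F6, the (R)-sodium nitronate F7, the (R)-dimethyl acetal F8, the (R)-methoxy allylic alcohol F9, the (R)-enone F10 and the (R)-dibenzyl acetal enone F11. The catalyst-controlled reduction of step 7 turns the antipodes into diastereomers, 13 and the (1R,2′R) allylic alcohol F12, which are separated by chromatography. The route is rejoined at 13, at the cost of half the material.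

**Step 20.** Hydride may be delivered to the concave face, giving the 10R alcohol, because the angular methyl group on the convex face sits next to the carbonyl. The fallback sets out from enone 31 and replaces substrate control by reagent control. An oxazaborolidine-catalysed reduction with catecholborane is used, with the catalyst antipode that directs hydride to the convex face. It comes back at 32 and makes no new compound.

## Further compounds

F1 | step 13 | cis-fused 2-(benzyloxy)-4-[(tert-butyldiphenylsilyl)oxy]-3-(propan-2-yl)-7a-(prop-1-en-2-yl)octahydro-1-benzofuran (both anomers) | C1C[C@]2(C(C)=C)OC(OCc3ccccc3)[C@@H](C(C)C)[C@@H]2[C@H](O[Si](c3ccccc3)(c3ccccc3)C(C)(C)C)C1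
F2 | step 15 | 3-epi-3-deoxy-3-iodo derivative of 24 (iodine on the convex face) | C1CC(=O)[C@]2(C)C[C@@H](I)[C@@H](C(C)C)[C@@H]2[C@H](O[Si](c3ccccc3)(c3ccccc3)C(C)(C)C)C1
F3 | step 16 | 3,4-epoxide of 26 (oxygen on the convex face) | C1CC(=O)[C@]2(C)C[C@H]3O[C@@]3(C(C)C)[C@@H]2[C@H](O[Si](c4ccccc4)(c4ccccc4)C(C)(C)C)C1
F4 | step 16 | (1R,4S,5S,6R)-6-[(tert-butyldiphenylsilyl)oxy]-14-nordaucane-4,10-diol (C10 epimer from convex-face hydride drawn) | C1C[C@H](O)[C@]2(C)CC[C@](O)(C(C)C)[C@@H]2[C@H](O[Si](c3ccccc3)(c3ccccc3)C(C)(C)C)C1
F5 | step 2 | 3-hydroxy-2-[(2R)-3-methyl-1-nitrobutan-2-yl]cyclohex-2-en-1-one | O=C1CCCC(O)=C1[C@@H](C(C)C)C[N+](=O)[O-]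
F6 | step 2 | 3-methoxy-2-[(2R)-3-methyl-1-nitrobutan-2-yl]cyclohex-2-en-1-one | O=C1CCCC(OC)=C1[C@@H](C(C)C)C[N+](=O)[O-]
F7 | step 2 | sodium (2R)-2-(2-methoxy-6-oxocyclohex-1-en-1-yl)-3-methylbutane-1-nitronate | O=C1CCCC(OC)=C1[C@@H](C(C)C)C=[N+]([O-])[O-].[Na+]
F8 | step 2 | 2-[(2R)-1,1-dimethoxy-3-methylbutan-2-yl]-3-methoxycyclohex-2-en-1-one | O=C1CCCC(OC)=C1[C@@H](C(C)C)C(OC)OC
F9 | step 2 | 2-[(2R)-1,1-dimethoxy-3-methylbutan-2-yl]-3-methoxycyclohex-2-en-1-ol | OC1CCCC(OC)=C1[C@@H](C(C)C)C(OC)OC
F10 | step 2 | 2-[(2R)-1,1-dimethoxy-3-methylbutan-2-yl]cyclohex-2-en-1-one | O=C1CCCC=C1[C@@H](C(C)C)C(OC)OC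
F11 | step 2 | 2-[(2R)-1,1-bis(benzyloxy)-3-methylbutan-2-yl]cyclohex-2-en-1-one | O=C1CCCC=C1[C@@H](C(C)C)C(OCc2ccccc2)OCc2ccccc2
F12 | step 2 | (1R)-2-[(2R)-1,1-bis(benzyloxy)-3-methylbutan-2-yl]cyclohex-2-en-1-ol | C1CC=C([C@@H](C(C)C)C(OCc2ccccc2)OCc2ccccc2)[C@H](O)C1
F0 | step 20 | none | none
A1 | alternative 1 | cis-7-methyl-1,4-dioxaspiro[4.4]nonane-6,7-dicarbaldehyde | O=C[C@]1(C)CCC2(OCCO2)[C@@H]1C=O
A2 | alternative 1 | 3-chloro-2-(chloromethyl)prop-1-ene | C=C(CCl)CCl
A3 | alternative 1 | 8-methylene bicyclic 6,10-diol with C4 dioxolane | C=C1C[C@H](O)[C@]2(C)CCC3(OCCO3)[C@@H]2[C@H](O)C1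
A4 | alternative 2 | 2,6-dimethylbenzo-1,4-quinone | CC1=CC(=O)C=C(C)C1=O
A5 | alternative 2 | trimethyl(4-methylpenta-1,2-dien-3-yl)silane | C=C=C(C(C)C)[Si](C)(C)C
A6 | alternative 2 | cis-fused silylcyclopentene-annulated ene-dione | CC=1C(=O)[C@]2(C)CC([Si](C)(C)C)=C(C(C)C)[C@@H]2C(=O)C=1
A7 | alternative 3 | 1-isopropyl-4,7-dimethoxy-1-(triethylsilyloxy)indane | COc1ccc(OC)c2c1CC[C@]2(O[Si](CC)(CC)CC)C(C)C
A8 | alternative 3 | ethyl diazoacetate | CCOC(=O)C=[N+]=[N-]
A9 | alternative 3 | ethyl 1-isopropyl-4,8-dimethoxy-1-(triethylsilyloxy)-1,2,3,6-tetrahydroazulene-6-carboxylate | CCOC(=O)[C@H]1C=C(OC)C2=C(C(OC)=C1)[C@@](O[Si](CC)(CC)CC)(C(C)C)CC2
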